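## Retrosynthetic overview

1. The last disconnection is the two aryl silyl ethers of flavanone 13 (global desilylation to the target 14).
2. Ring C of 13 is cut at O1–C2 and at C4–C4a, which gives phenol 6 and cinnamoyl chloride 10. They are joined in one flask by magnesium-phenoxide-templated ortho-acylation followed by a catalytic asymmetric 6-endo oxa-Michael closure that sets C2.
3. Enabling feature: in ring A the free O1–H sits next to the only unsubstituted ortho carbon, C4a (C8 carries the prenyl group, O5 is silylated), so O1–C8a=C4a acts as a 1,3-O,C-dinucleophile. In ring C the 1,3-relationship of O1 and the C4 carbonyl is the retron of an oxa-Michael addition.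
4. Phenol 6 comes from 5-methoxyresorcinol by monosilylation, MOM protection, directed ortho-metalation/prenylation between OMOM and OMe, and MOM removal. Acid chloride 10 comes from p-coumaric acid.
5. Ring order: rings A and B are bought; ring C is the only ring formed (step 7).

Key step: step 7

Remark on the chemistry: the thiourea pseudoenantiomer (quinidine- or quinine-derived) that closes ring C to the 2S series is chosen by a test run.

## Route

Step 1
Reactants: 1 5-methoxyresorcinol
Product: 2 3-methoxy-5-(triisopropylsilyloxy)phenol
Conditions: TIPSCl (1.0 equiv), imidazole, DMF, 0 °C to rt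
Reagents that add atoms: triisopropylsilyl chloride, CC(C)[Si](Cl)(C(C)C)C(C)C
Why: Silylation of one of the two equivalent phenols with one equivalent of a bulky chlorosilane (statistical desymmetrisation) should give the mono-ether, which is separated from recovered diol and bis-ether.

Step 2
Reactants: 2 3-methoxy-5-(triisopropylsilyloxy)phenol
Product: 3 [3-methoxy-5-(methoxymethoxy)phenoxy]triisopropylsilane
Conditions: MOMCl, i-Pr2NEt, CH2Cl2, 0 °C to rt
Reagents that add atoms: chloromethyl methyl ether, COCCl
Why: O-Alkylation of the phenol with the α-chloro ether (Williamson-type etherification) installs the MOM group that directs the metalation of step 3.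

Step 3
Reactants: 3 [3-methoxy-5-(methoxymethoxy)phenoxy]triisopropylsilane
Product: 5 [3-methoxy-5-(methoxymethoxy)-4-(3-methylbut-2-en-1-yl)phenoxy]triisopropylsilane, via aryllithium 4 (not isolated)
Conditions: n-BuLi, TMEDA, THF, 0 °C; then CuI (10 mol%), prenyl bromide, −78 °C to rt
Reagents that add atoms: prenyl bromide (1-bromo-3-methylbut-2-ene), CC(C)=CCBr
Why: Directed ortho-metalation should occur at the carbon flanked by the coordinating OMOM and OMe groups (the other position ortho to OMOM is shielded by the non-coordinating OTIPS group), and copper-catalysed allylic substitution of prenyl bromide at its primary carbon then gives the prenyl arene.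

Step 4
Reactants: 5 [3-methoxy-5-(methoxymethoxy)-4-(3-methylbut-2-en-1-yl)phenoxy]triisopropylsilane
Product: 6 3-methoxy-2-(3-methylbut-2-en-1-yl)-5-(triisopropylsilyloxy)phenol
Conditions: TsOH·H2O (cat.), MeOH, rt
Reagents that add atoms: none
Why: Acid-catalysed transacetalisation of the aryl MOM ether to methanol frees the phenol, and the aryl TIPS ether and the prenyl alkene should tolerate catalytic acid at room temperature.

Step 5
Reactants: 7 p-coumaric acid
Product: 9 (E)-3-[4-(tert-butyldimethylsilyloxy)phenyl]acrylic acid, via silyl ester 8 (not isolated)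
Conditions: TBSCl (2.2 equiv), imidazole, DMF, rt; then AcOH, THF, H2O, rt
Reagents that add atoms: tert-butyldimethylsilyl chloride, CC(C)(C)[Si](C)(C)Cl
Why: Silylation of both the phenol and the acid followed by selective hydrolysis of the far more labile silyl ester leaves the aryl TBS ether and the free acid.

Step 6
Reactants: 9 (E)-3-[4-(tert-butyldimethylsilyloxy)phenyl]acrylic acid
Product: 10 (E)-3-[4-(tert-butyldimethylsilyloxy)phenyl]acryloyl chloride
Conditions: (COCl)2, DMF (cat.), CH2Cl2, 0 °C to rt; volatiles removed, used crude
Reagents that add atoms: oxalyl chloride, O=C(Cl)C(Cl)=O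
Why: Vilsmeier-type activation with oxalyl chloride and catalytic DMF converts the acid into the acid chloride without affecting the aryl silyl ether or the E-alkene.

Step 7
Reactants: 6 3-methoxy-2-(3-methylbut-2-en-1-yl)-5-(triisopropylsilyloxy)phenol; 10 (E)-3-[4-(tert-butyldimethylsilyloxy)phenyl]acryloyl chloride
Product: 13 (2S)-2-[4-(tert-butyldimethylsilyloxy)phenyl]-7-methoxy-8-(3-methylbut-2-en-1-yl)-5-(triisopropylsilyloxy)-2,3-dihydro-4H-chromen-4-one, via bromomagnesium phenoxide 11 (not isolated), via chalcone 12 (not isolated)
Conditions: EtMgBr (1.0 equiv), Et2O then PhMe, 0 °C; 10, PhMe, 0 °C to rt; 1,4-dioxane (precipitates MgBrCl); then 1-[3,5-bis(trifluoromethyl)phenyl]-3-(6'-methoxycinchonan-9-yl)thiourea (10 mol%, 9-epi-quinidine or 9-epi-quinine series, chosen for the 2S configuration), PhMe, −20 °C; AcOH quench (one flask, no work-up in between)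
Reagents that add atoms: none
Why: Deprotonation of 6 gives the bromomagnesium phenoxide 11, whose magnesium binds the acyl chloride oxygen so that the only free ortho carbon, C4a, attacks the acyl carbon through a six-membered chelate (metal-template ortho-acylation of magnesium phenoxides is the closest known reaction type); rearomatisation gives the 2'-hydroxychalcone 12 as its MgBrCl adduct, in which O1 and the C4 carbonyl are held syn so that no uncatalysed closure occurs. Precipitation of the magnesium salt with dioxane frees 12, and the cinchona thiourea then closes ring C by a 6-endo-trig oxa-Michael addition of O1 to C2, the organocatalytic counterpart of the chalcone isomerase cyclisation of 2'-hydroxychalcones. The C2 stereocentre is set by the catalyst: the thiourea hydrogen-bonds the C4 carbonyl while the quinuclidine nitrogen deprotonates O1–H, so the phenoxide adds to one enantioface of C2 inside the ion pair, and the catalyst series that gives 2S is used. The selectivities needed are C- over O-acylation and ortho over para attack (secured by the magnesium chelate and by the prenyl block at C8), closure through O1 and not O5 (O5 is silylated), and kinetic control over the reversible ring opening (low temperature, acid quench, and the 6'-silyloxy group that twists the ketone out of conjugation and drives the closure).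

Step 8
Reactants: 13 (2S)-2-[4-(tert-butyldimethylsilyloxy)phenyl]-7-methoxy-8-(3-methylbut-2-en-1-yl)-5-(triisopropylsilyloxy)-2,3-dihydro-4H-chromen-4-one
Product: 14 Mundulea flavanone B, (2S)-5-hydroxy-2-(4-hydroxyphenyl)-7-methoxy-8-(3-methylbut-2-en-1-yl)-2,3-dihydro-4H-chromen-4-one
Conditions: Bu4NF, AcOH (1:1), THF, 0 °C
Reagents that add atoms: none
Why: Fluoride cleaves both aryl silyl ethers by Si–F bond formation, and the acetic acid buffer keeps the liberated phenoxides protonated so that C2 should not be scrambled by retro-oxa-Michael ring opening.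

## Compound list

1 | 5-methoxyresorcinol (5-methoxybenzene-1,3-diol) | COc1cc(O)cc(O)c1 | starting material
2 | 3-methoxy-5-(triisopropylsilyloxy)phenol | COc1cc(O)cc(O[Si](C(C)C)(C(C)C)C(C)C)c1 | intermediate
3 | [3-methoxy-5-(methoxymethoxy)phenoxy]triisopropylsilane | COCOc1cc(OC)cc(O[Si](C(C)C)(C(C)C)C(C)C)c1 | intermediate
4 | [2-methoxy-6-(methoxymethoxy)-4-(triisopropylsilyloxy)phenyl]lithium (not isolated) | [Li]c1c(OC)cc(O[Si](C(C)C)(C(C)C)C(C)C)cc1OCOC | intermediate
5 | [3-methoxy-5-(methoxymethoxy)-4-(3-methylbut-2-en-1-yl)phenoxy]triisopropylsilane | COCOc1cc(O[Si](C(C)C)(C(C)C)C(C)C)cc(OC)c1CC=C(C)C | intermediate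
6 | 3-methoxy-2-(3-methylbut-2-en-1-yl)-5-(triisopropylsilyloxy)phenol | COc1cc(O[Si](C(C)C)(C(C)C)C(C)C)cc(O)c1CC=C(C)C | intermediate
7 | p-coumaric acid, (E)-3-(4-hydroxyphenyl)acrylic acid | OC(=O)/C=C/c1ccc(O)cc1 | starting material
8 | tert-butyldimethylsilyl (E)-3-[4-(tert-butyldimethylsilyloxy)phenyl]acrylate (not isolated) | CC(C)(C)[Si](C)(C)OC(=O)/C=C/c1ccc(O[Si](C)(C)C(C)(C)C)cc1 | intermediate
9 | (E)-3-[4-(tert-butyldimethylsilyloxy)phenyl]acrylic acid | OC(=O)/C=C/c1ccc(O[Si](C)(C)C(C)(C)C)cc1 | intermediate
10 | (E)-3-[4-(tert-butyldimethylsilyloxy)phenyl]acryloyl chloride | ClC(=O)/C=C/c1ccc(O[Si](C)(C)C(C)(C)C)cc1 | intermediate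
11 | bromomagnesium 3-methoxy-2-(3-methylbut-2-en-1-yl)-5-(triisopropylsilyloxy)phenoxide (not isolated) | COc1cc(O[Si](C(C)C)(C(C)C)C(C)C)cc(O[Mg]Br)c1CC=C(C)C | intermediate
12 | (E)-3-[4-(tert-butyldimethylsilyloxy)phenyl]-1-[2-hydroxy-4-methoxy-3-(3-methylbut-2-en-1-yl)-6-(triisopropylsilyloxy)phenyl]prop-2-en-1-one (not isolated) | COc1cc(O[Si](C(C)C)(C(C)C)C(C)C)c(C(=O)/C=C/c2ccc(O[Si](C)(C)C(C)(C)C)cc2)c(O)c1CC=C(C)C | intermediate
13 | (2S)-2-[4-(tert-butyldimethylsilyloxy)phenyl]-7-methoxy-8-(3-methylbut-2-en-1-yl)-5-(triisopropylsilyloxy)-2,3-dihydro-4H-chromen-4-one | COc1cc(O[Si](C(C)C)(C(C)C)C(C)C)c2c(c1CC=C(C)C)O[C@H](c1ccc(O[Si](C)(C)C(C)(C)C)cc1)CC2=O | intermediate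
14 | Mundulea flavanone B, (2S)-5-hydroxy-2-(4-hydroxyphenyl)-7-methoxy-8-(3-methylbut-2-en-1-yl)-2,3-dihydro-4H-chromen-4-one | COc1cc(O)c2c(c1CC=C(C)C)O[C@H](c1ccc(O)cc1)CC2=O | target

## Step count and risks

Total step count: 8. Longest linear sequence: 6 steps (steps 1, 2, 3, 4, 7, 8).

Steps most likely to fail:

Step 7. O-acylation of the phenoxide may compete with the templated C-acylation. Above all, the ring closure may show insufficient enantiofacial discrimination, or the selectivity may erode through reversible retro-oxa-Michael ring opening under the basic catalyst. The fallback sets out from 6 and 10 and comes back at 13. The magnesium-template acylation is run alone and worked up to give chalcone 12. NaOAc in EtOH at 50 °C closes it without chiral control to the racemic 2-[4-(tert-butyldimethylsilyloxy)phenyl]-7-methoxy-8-(3-methylbut-2-en-1-yl)-5-(triisopropylsilyloxy)-2,3-dihydro-4H-chromen-4-one F1. Kinetic resolution by asymmetric transfer hydrogenation with [RhCl(C5Me5)(TsDPEN)] and HCO2H/Et3N follows, using the TsDPEN enantiomer that reduces the 2R ketone. That enantiomer is converted into the cis-(2R,4R)-flavan-4-ol F2, and the unreduced 2S ketone 13 is separated by chromatography.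

Step 3. Lithiation may occur at the wrong ring carbon, the silyl group may shift from oxygen to a lithiated ortho carbon, or allylic transposition may deliver a 1,1-dimethylallyl group instead of prenyl. The fallback sets out from 2 and comes back at 6, without any organolithium. O-Alkylation of 2 with methyl 2-methylbut-3-en-2-yl carbonate and Pd(PPh3)4 in THF gives the aryl 1,1-dimethylallyl ether, triisopropyl{3-methoxy-5-[(2-methylbut-3-en-2-yl)oxy]phenoxy}silane F3. Heating in toluene triggers the aromatic Claisen rearrangement, which should place the prenyl group on the ortho carbon between the oxygen and OMe (the other ortho carbon is shielded by OTIPS) and frees the phenol of 6 in the same event.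

Step 4. Under acid the freed ortho hydroxyl may add across the prenyl double bond (closure to a 2,2-dimethylchroman), or the TIPS ether may be lost. The fallback sets out from 2 and comes back at 6 and avoids the acetal altogether. The sodium phenoxide of 2 (NaH, toluene) is C-alkylated with prenyl bromide in the non-polar medium, which should favour the less hindered ortho carbon between the oxygen and OMe. No compound outside the list is made (F0).

## Further compounds

F1 | step 7 | racemic 2-[4-(tert-butyldimethylsilyloxy)phenyl]-7-methoxy-8-(3-methylbut-2-en-1-yl)-5-(triisopropylsilyloxy)-2,3-dihydro-4H-chromen-4-one | COc1cc(O[Si](C(C)C)(C(C)C)C(C)C)c2c(c1CC=C(C)C)OC(c1ccc(O[Si](C)(C)C(C)(C)C)cc1)CC2=O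
F2 | step 7 | (2R,4R)-2-[4-(tert-butyldimethylsilyloxy)phenyl]-7-methoxy-8-(3-methylbut-2-en-1-yl)-5-(triisopropylsilyloxy)-3,4-dihydro-2H-chromen-4-ol | COc1cc(O[Si](C(C)C)(C(C)C)C(C)C)c2c(c1CC=C(C)C)O[C@@H](c1ccc(O[Si](C)(C)C(C)(C)C)cc1)C[C@H]2O
F3 | step 3 | triisopropyl{3-methoxy-5-[(2-methylbut-3-en-2-yl)oxy]phenoxy}silane | COc1cc(OC(C)(C)C=C)cc(O[Si](C(C)C)(C(C)C)C(C)C)c1
F0 | step 4 | none | none
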